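The bond cut is the one between the ester oxymethylene carbon and the tertiary carbinol carbon of the cyclohexane ring, next to the lactone ring fusion: this 1-hydroxy-1-(acyloxymethyl)cyclohexane unit is read as the adduct of an acyloxymethyl carbanion and a ring ketone. In one operation a samarium diiodide Barbier coupling joins the complete left-hand acid, as its iodomethyl ester, to the right-hand ring and sets the quaternary carbinol centre by attack on the convex face of a cis-fused bicycle. The ketone partner does not resemble the product: a cis-fused lactol silyl acetal made from (S)-cryptone hides the later lactone carbonyl carbon as an ether CH2 and the later alkene carbon as an acetal carbon.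

Key step: step 14

Remark: lactol, acetal and diol carbons that form as epimer mixtures are written without configuration because the epimers converge later; 1, 2 and (tributylstannyl)methanol are taken as purchasable; TIPS stands for triisopropylsilyl.

Step 1
Reactants: 1 tert-butyl (triphenyl-λ5-phosphanylidene)acetate; 2 (chloromethoxy)triisopropylsilane
Product: 4 tert-butyl 3-(triisopropylsilyloxy)-2-(triphenyl-λ5-phosphanylidene)propanoate, via phosphonium chloride 3 (not isolated)
Conditions: 1 (2 equiv), toluene, 0 °C to rt; phosphonium chloride by-product filtered off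
Reagents that add atoms: none
Why: C-alkylation of an ester-stabilised ylide by a reactive α-chloro ether followed by transylidation with the second equivalent of 1 is a standard entry to α-substituted stabilised ylides, and no stereocentre is formed.

Step 2
Reactants: 5 3-methylbutanal; 6 but-3-en-2-one
Product: 8 (R)-4-isopropylcyclohex-2-en-1-one, via (R)-2-isopropyl-5-oxohexanal 7 (not isolated)
Conditions: (R)-2-[methoxy(diphenyl)methyl]pyrrolidine (5 mol%), ethyl 3,4-dihydroxybenzoate (20 mol%), neat, 4 °C; then LiOH, i-PrOH, rt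
Reagents that add atoms: none
Why: enamine-catalysed Michael addition followed by intramolecular aldol condensation (Robinson-type annulation) should work because the diarylprolinol ether shields one enamine face, so the enone adds to the other face and sets the isopropyl-bearing centre as R.

Step 3
Reactants: 8 (R)-4-isopropylcyclohex-2-en-1-one
Product: 10 (3R,4R)-4-isopropyl-3-vinylcyclohex-1-en-1-yl trifluoromethanesulfonate, via bromomagnesium enolate 9 (not isolated)
Conditions: CH2=CHMgBr, CuBr·SMe2 (10 mol%), THF, −78 to −40 °C; then PhNTf2, −78 °C to rt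
Reagents that add atoms: vinylmagnesium bromide (C=C[Mg]Br); N-phenylbis(trifluoromethanesulfonimide) (O=S(=O)(N(c1ccccc1)S(=O)(=O)C(F)(F)F)C(F)(F)F)
Why: copper-catalysed conjugate addition followed by O-sulfonylation of the regiodefined enolate should work because the vinyl group enters anti to the neighbouring isopropyl group, which sets the 3,4-trans relationship, and the enolate is trapped before it can equilibrate.

Step 4
Reactants: 10 (3R,4R)-4-isopropyl-3-vinylcyclohex-1-en-1-yl trifluoromethanesulfonate
Product: 12 (3R,4R)-3-formyl-4-isopropylcyclohex-1-en-1-yl trifluoromethanesulfonate, via vicinal diol 11 (not isolated)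
Conditions: OsO4 (2 mol%), NaIO4 (4 equiv), 2,6-lutidine, 1,4-dioxane/H2O 3:1, rt
Reagents that add atoms: osmium tetroxide (O=[Os](=O)(=O)=O); sodium periodate ([Na+].[O-]I(=O)(=O)=O)
Why: Lemieux–Johnson cleavage should be selective because OsO4 prefers the monosubstituted vinyl group to the electron-poor enol triflate double bond, and the buffered medium should leave the α-centre trans to isopropyl.

Step 5
Reactants: 12 (3R,4R)-3-formyl-4-isopropylcyclohex-1-en-1-yl trifluoromethanesulfonate; 4 tert-butyl 3-(triisopropylsilyloxy)-2-(triphenyl-λ5-phosphanylidene)propanoate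
Product: 13 tert-butyl (E)-3-[(1S,6R)-6-isopropyl-3-(trifluoromethanesulfonyloxy)cyclohex-2-en-1-yl]-2-[(triisopropylsilyloxy)methyl]prop-2-enoate
Conditions: toluene, 80 °C
Reagents that add atoms: none
Why: Wittig olefination with an α-substituted ester-stabilised ylide should place the ring carbon trans to the ester (E) under the usual thermodynamic control of stabilised ylides, and the ring centres are not touched.

Step 6
Reactants: 13 tert-butyl (E)-3-[(1S,6R)-6-isopropyl-3-(trifluoromethanesulfonyloxy)cyclohex-2-en-1-yl]-2-[(triisopropylsilyloxy)methyl]prop-2-enoate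
Product: 14 tert-butyl (E)-3-[(1R,6R)-3-(hydroxymethyl)-6-isopropylcyclohex-2-en-1-yl]-2-[(triisopropylsilyloxy)methyl]prop-2-enoate
Conditions: Bu3SnCH2OH, Pd(PPh3)4 (5 mol%), LiCl, 1,4-dioxane, 100 °C
Reagents that add atoms: (tributylstannyl)methanol (CCCC[Sn](CCCC)(CCCC)CO)
Why: Stille coupling of an alkenyl triflate with a hydroxymethyl stannane, with chloride assisting transmetallation, should install the allylic CH2OH without touching the acrylate or any stereocentre.

Step 7
Reactants: 14 tert-butyl (E)-3-[(1R,6R)-3-(hydroxymethyl)-6-isopropylcyclohex-2-en-1-yl]-2-[(triisopropylsilyloxy)methyl]prop-2-enoate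
Product: 15 tert-butyl (E)-3-{(1R,6R)-6-isopropyl-3-[(triisopropylsilyloxy)methyl]cyclohex-2-en-1-yl}-2-[(triisopropylsilyloxy)methyl]prop-2-enoate
Conditions: i-Pr3SiCl, imidazole, DMF, rt
Reagents that add atoms: chlorotriisopropylsilane (CC(C)[Si](Cl)(C(C)C)C(C)C)
Why: imidazole-promoted silylation of an unhindered primary allylic alcohol is reliable and forms no stereocentre.

Step 8
Reactants: 15 tert-butyl (E)-3-{(1R,6R)-6-isopropyl-3-[(triisopropylsilyloxy)methyl]cyclohex-2-en-1-yl}-2-[(triisopropylsilyloxy)methyl]prop-2-enoate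
Product: 17 (E)-3-{(1R,6R)-6-isopropyl-3-[(triisopropylsilyloxy)methyl]cyclohex-2-en-1-yl}-2-[(triisopropylsilyloxy)methyl]prop-2-enoic acid, via trimethylsilyl ester 16 (not isolated)
Conditions: Me3SiOTf, 2,6-lutidine, CH2Cl2, 0 °C; then H2O
Reagents that add atoms: trimethylsilyl trifluoromethanesulfonate (C[Si](C)(C)OS(=O)(=O)C(F)(F)F)
Why: silyl-triflate-mediated cleavage of a tert-butyl ester (loss of 2-methylpropene, then hydrolysis of the silyl ester) should spare the primary silyl ethers and the alkene geometry because no strong protic acid is present.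

Step 9
Reactants: 17 (E)-3-{(1R,6R)-6-isopropyl-3-[(triisopropylsilyloxy)methyl]cyclohex-2-en-1-yl}-2-[(triisopropylsilyloxy)methyl]prop-2-enoic acid
Product: 19 iodomethyl (E)-3-{(1R,6R)-6-isopropyl-3-[(triisopropylsilyloxy)methyl]cyclohex-2-en-1-yl}-2-[(triisopropylsilyloxy)methyl]prop-2-enoate, via chloromethyl ester 18 (not isolated)
Conditions: ClCH2OSO2Cl, NaHCO3, Bu4NHSO4 (10 mol%), CH2Cl2/H2O, rt; then NaI, acetone, rt, dark
Reagents that add atoms: chloromethyl chlorosulfate (ClCOS(=O)(=O)Cl); sodium iodide ([Na+].[I-])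
Why: phase-transfer O-alkylation of the carboxylate by the chlorosulfate followed by Finkelstein exchange is the standard route to iodomethyl esters and touches no stereocentre.

Step 10
Reactants: 5 3-methylbutanal; 6 but-3-en-2-one
Product: 21 (S)-4-isopropylcyclohex-2-en-1-one, via (S)-2-isopropyl-5-oxohexanal 20 (not isolated)
Conditions: (S)-2-[methoxy(diphenyl)methyl]pyrrolidine (5 mol%), ethyl 3,4-dihydroxybenzoate (20 mol%), neat, 4 °C; then LiOH, i-PrOH, rt
Reagents that add atoms: none
Why: the same enamine Michael addition and aldol condensation as in step 2, run with the enantiomeric catalyst, should set the isopropyl-bearing centre as S.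

Step 11
Reactants: 21 (S)-4-isopropylcyclohex-2-en-1-one
Product: 23 (3S,4S)-2-(hydroxymethyl)-4-isopropyl-3-vinylcyclohexan-1-one (3,4-trans; C2 epimers), via trimethylsilyl enol ether 22 (not isolated)
Conditions: CH2=CHMgBr, CuBr·SMe2 (10 mol%), Me3SiCl, THF, −78 °C; crude 22, then aq. HCHO, Yb(OTf)3 (10 mol%), THF, rt
Reagents that add atoms: vinylmagnesium bromide (C=C[Mg]Br); chlorotrimethylsilane (C[Si](C)(C)Cl); formaldehyde (C=O)
Why: copper-catalysed conjugate addition anti to the isopropyl group with silyl trapping, then Lewis-acid-mediated Mukaiyama aldol hydroxymethylation of the regiodefined enol ether, should set the 3,4-trans relationship, while the C2 centre is left to be corrected in step 12.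

Step 12
Reactants: 23 (3S,4S)-2-(hydroxymethyl)-4-isopropyl-3-vinylcyclohexan-1-one
Product: 26 (3aR,7S,7aS)-1-hydroxy-7-isopropylhexahydro-2-benzofuran-4(1H)-one (cis-fused; 1-epimers), via secondary ozonide 24 (not isolated), via keto aldehyde 25 (not isolated)
Conditions: O3, CH2Cl2, −78 °C; PPh3, −78 °C to rt; then pyridinium p-toluenesulfonate (20 mol%), CH2Cl2, 40 °C
Reagents that add atoms: ozone ([O-][O+]=O)
Why: ozonolysis with reductive work-up turns the only alkene into an aldehyde that closes onto the hydroxymethyl group as a lactol, and acid-mediated enolisation of the ketone lets the ring-fusion carbon next to it equilibrate, so the cis-fused lactol, which avoids the strain of a trans-fused five-membered ether ring, should accumulate while the centre α to the lactol carbon stays trans to isopropyl.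

Step 13
Reactants: 26 (3aR,7S,7aS)-1-hydroxy-7-isopropylhexahydro-2-benzofuran-4(1H)-one
Product: 27 (3aR,7S,7aS)-7-isopropyl-1-(triethylsilyloxy)hexahydro-2-benzofuran-4(1H)-one (1-epimers)
Conditions: Et3SiCl, imidazole, CH2Cl2, 0 °C
Reagents that add atoms: chlorotriethylsilane (CC[Si](Cl)(CC)CC)
Why: O-silylation of the lactol hydroxyl removes the only acidic proton before the organometallic step and changes no ring stereocentre.

Step 14
Reactants: 19 iodomethyl ester of acid 17; 27 (3aR,7S,7aS)-7-isopropyl-1-(triethylsilyloxy)hexahydro-2-benzofuran-4(1H)-one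
Product: 29 coupled lactol (acyloxymethyl carbinol from 19 at C4 of the 1-hydroxy bicyclic core; tertiary OH cis to the C3a–C3 bond), via triethylsilyl acetal adduct 28 (not isolated)
Conditions: SmI2 (2.5 equiv, 0.1 M in THF), 27 (2 equiv), THF, −40 to 0 °C, slow addition of 19; then aq. citric acid, THF, 0 °C
Reagents that add atoms: none
Why: Proposed new method: samarium diiodide should reduce the weak carbon–iodine bond of the α-acyloxy iodide 19 to the acyloxymethyl radical and on to an acyloxymethylsamarium species, which adds to the ketone of 27 that is present in excess from the start (Barbier mode), so that carbonyl addition can outrun a 1,2-acyl shift; the closest known reaction type is the samarium Barbier alkoxymethylation of ketones with benzyl chloromethyl ether, and α-acyloxyalkyl zinc and copper reagents show that an ester on the metallated carbon is tolerated. No ring is closed in this step. The only new stereocentre, the quaternary carbinol carbon, is controlled by the substrate: in the cis-fused bicycle the CH2–O bond on the ring-fusion carbon next to the carbonyl lies on the concave side, so the nucleophile enters anti to it on the convex face and the hydroxyl ends cis to that bond, as the later lactone requires. The step needs chemoselectivity for the carbon–iodine bond over ketyl formation and over the hindered trisubstituted acrylate, which the easy reduction of an α-acyloxy iodide and the absence of any Michael acceptor in 27 should secure, and it needs the facial selectivity that the cis ring fusion provides. Mild aqueous acid then frees the lactol from the anomeric silyl group while the primary triisopropylsilyl ethers stay.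

Step 15
Reactants: 29 coupled lactol; 4 tert-butyl 3-(triisopropylsilyloxy)-2-(triphenyl-λ5-phosphanylidene)propanoate
Product: 30 ring-opened hydroxymethyl bis-acrylate (lactol carbon of 29 now an (E)-CH=C(CH2OTIPS)CO2t-Bu arm; free CH2OH on the neighbouring ring carbon; arms cis)
Conditions: 4 (3 equiv), toluene, 90 °C
Reagents that add atoms: none
Why: Wittig olefination of the lactol through its hydroxy aldehyde tautomer with the stabilised α-substituted ylide should give the (E)-acrylate (ring carbon trans to the ester), and the ring centres are not involved.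

Step 16
Reactants: 30 ring-opened hydroxymethyl bis-acrylate
Product: 32 carboxylic acid (free CH2OH of 30 oxidised to CO2H), via aldehyde 31 (not isolated)
Conditions: TEMPO (20 mol%), PhI(OAc)2 (2.5 equiv), MeCN/H2O 1:1, rt
Reagents that add atoms: water (O)
Why: oxoammonium oxidation of the only unprotected primary alcohol to the aldehyde, hydration and a second oxidation should give the acid, since the tertiary alcohol and the silyl ethers are inert and the mildly acidic medium should not epimerise the α-carbon.

Step 17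
Reactants: 32 carboxylic acid
Product: 33 seco acid triol (32 with all three triisopropylsilyl ethers removed)
Conditions: HF·pyridine, pyridine, THF, 0 °C to rt
Reagents that add atoms: none
Why: buffered fluoride cleaves the three primary silyl ethers and should leave the esters, the tertiary alcohol and all stereocentres untouched.

Step 18
Reactants: 33 seco acid triol
Product: 35 tert-butyl ester of the target (seven-membered lactone closed), via mixed anhydride 34 (not isolated)
Conditions: 2,4,6-Cl3C6H2COCl, Et3N, THF, rt; then DMAP, toluene (2 mM), rt, slow addition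
Reagents that add atoms: 2,4,6-trichlorobenzoyl chloride (O=C(Cl)c1c(Cl)cc(Cl)cc1Cl)
Why: Yamaguchi lactonisation should close the seven-membered ring selectively because only the allylic hydroxyl on the (E)-acrylate arm is held beside the activated carboxyl by the cis ring substituents and the alkene geometry, so at high dilution it should outrun acylation of the two remote hydroxyls, and no stereocentre changes.

Step 19
Reactants: 35 tert-butyl ester of the target
Product: 37 target CNP0361406.3, via persilylated trimethylsilyl ester 36 (not isolated)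
Conditions: Me3SiOTf (6 equiv), 2,6-lutidine (8 equiv), CH2Cl2, 0 °C; then citric acid, MeOH/H2O, rt
Reagents that add atoms: trimethylsilyl trifluoromethanesulfonate (C[Si](C)(C)OS(=O)(=O)C(F)(F)F)
Why: silyl-triflate-mediated cleavage of the tert-butyl ester with transient silylation of the hydroxyls, undone by mild acid, avoids both strong protic acid and base, so the lactone, the linking ester and the epimerisable lactone α-carbon should survive.

Compound list

1 | tert-butyl (triphenyl-λ5-phosphanylidene)acetate | CC(C)(C)OC(=O)C=P(c1ccccc1)(c1ccccc1)c1ccccc1 | starting material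
2 | (chloromethoxy)triisopropylsilane | ClCO[Si](C(C)C)(C(C)C)C(C)C | starting material
3 | [1-tert-butoxy-1-oxo-3-(triisopropylsilyloxy)propan-2-yl]triphenylphosphonium chloride (racemic) | CC(C)(C)OC(=O)C(CO[Si](C(C)C)(C(C)C)C(C)C)[P+](c1ccccc1)(c1ccccc1)c1ccccc1.[Cl-] | intermediate
4 | tert-butyl 3-(triisopropylsilyloxy)-2-(triphenyl-λ5-phosphanylidene)propanoate | CC(C)(C)OC(=O)C(CO[Si](C(C)C)(C(C)C)C(C)C)=P(c1ccccc1)(c1ccccc1)c1ccccc1 | intermediate
5 | 3-methylbutanal | CC(C)CC=O | starting material
6 | but-3-en-2-one | CC(=O)C=C | starting material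
7 | (R)-2-isopropyl-5-oxohexanal | CC(C)[C@H](C=O)CCC(C)=O | intermediate
8 | (R)-4-isopropylcyclohex-2-en-1-one ((R)-cryptone) | CC(C)[C@H]1CCC(=O)C=C1 | intermediate
9 | bromomagnesium (3R,4R)-4-isopropyl-3-vinylcyclohex-1-en-1-olate | CC(C)[C@H]1CCC(O[Mg]Br)=C[C@@H]1C=C | intermediate
10 | (3R,4R)-4-isopropyl-3-vinylcyclohex-1-en-1-yl trifluoromethanesulfonate | CC(C)[C@H]1CCC(OS(=O)(=O)C(F)(F)F)=C[C@@H]1C=C | intermediate
11 | (3R,4R)-3-(1,2-dihydroxyethyl)-4-isopropylcyclohex-1-en-1-yl trifluoromethanesulfonate (carbinol epimers) | CC(C)[C@H]1CCC(OS(=O)(=O)C(F)(F)F)=C[C@@H]1C(O)CO | intermediate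
12 | (3R,4R)-3-formyl-4-isopropylcyclohex-1-en-1-yl trifluoromethanesulfonate | CC(C)[C@H]1CCC(OS(=O)(=O)C(F)(F)F)=C[C@@H]1C=O | intermediate
13 | tert-butyl (E)-3-[(1S,6R)-6-isopropyl-3-(trifluoromethanesulfonyloxy)cyclohex-2-en-1-yl]-2-[(triisopropylsilyloxy)methyl]prop-2-enoate | CC(C)[C@H]1CCC(OS(=O)(=O)C(F)(F)F)=C[C@@H]1/C=C(\CO[Si](C(C)C)(C(C)C)C(C)C)C(=O)OC(C)(C)C | intermediate
14 | tert-butyl (E)-3-[(1R,6R)-3-(hydroxymethyl)-6-isopropylcyclohex-2-en-1-yl]-2-[(triisopropylsilyloxy)methyl]prop-2-enoate | CC(C)[C@H]1CCC(CO)=C[C@@H]1/C=C(\CO[Si](C(C)C)(C(C)C)C(C)C)C(=O)OC(C)(C)C | intermediate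
15 | tert-butyl (E)-3-{(1R,6R)-6-isopropyl-3-[(triisopropylsilyloxy)methyl]cyclohex-2-en-1-yl}-2-[(triisopropylsilyloxy)methyl]prop-2-enoate | CC(C)[C@H]1CCC(CO[Si](C(C)C)(C(C)C)C(C)C)=C[C@@H]1/C=C(\CO[Si](C(C)C)(C(C)C)C(C)C)C(=O)OC(C)(C)C | intermediate
16 | trimethylsilyl ester of acid 17 | CC(C)[C@H]1CCC(CO[Si](C(C)C)(C(C)C)C(C)C)=C[C@@H]1/C=C(\CO[Si](C(C)C)(C(C)C)C(C)C)C(=O)O[Si](C)(C)C | intermediate
17 | (E)-3-{(1R,6R)-6-isopropyl-3-[(triisopropylsilyloxy)methyl]cyclohex-2-en-1-yl}-2-[(triisopropylsilyloxy)methyl]prop-2-enoic acid | CC(C)[C@H]1CCC(CO[Si](C(C)C)(C(C)C)C(C)C)=C[C@@H]1/C=C(\CO[Si](C(C)C)(C(C)C)C(C)C)C(=O)O | intermediate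
18 | chloromethyl ester of acid 17 | CC(C)[C@H]1CCC(CO[Si](C(C)C)(C(C)C)C(C)C)=C[C@@H]1/C=C(\CO[Si](C(C)C)(C(C)C)C(C)C)C(=O)OCCl | intermediate
19 | iodomethyl ester of acid 17 | CC(C)[C@H]1CCC(CO[Si](C(C)C)(C(C)C)C(C)C)=C[C@@H]1/C=C(\CO[Si](C(C)C)(C(C)C)C(C)C)C(=O)OCI | intermediate
20 | (S)-2-isopropyl-5-oxohexanal | CC(C)[C@@H](C=O)CCC(C)=O | intermediate
21 | (S)-4-isopropylcyclohex-2-en-1-one ((S)-cryptone) | CC(C)[C@@H]1CCC(=O)C=C1 | intermediate
22 | {[(3S,4S)-4-isopropyl-3-vinylcyclohex-1-en-1-yl]oxy}trimethylsilane (3,4-trans) | C[Si](C)(C)OC1=C[C@@H](C=C)[C@H](C(C)C)CC1 | intermediate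
23 | (3S,4S)-2-(hydroxymethyl)-4-isopropyl-3-vinylcyclohexan-1-one (3,4-trans; C2 epimers, mainly 2,3-trans) | O=C1CC[C@@H](C(C)C)[C@H](C=C)C1CO | intermediate
24 | secondary ozonide of 23 (1,2,4-trioxolan-3-yl in place of vinyl) | O=C1CC[C@@H](C(C)C)[C@H](C2OCOO2)C1CO | intermediate
25 | 2-(hydroxymethyl)-6-isopropyl-3-oxocyclohexane-1-carbaldehyde (formyl trans to isopropyl; open form of 26) | O=C1CC[C@@H](C(C)C)[C@H](C=O)C1CO | intermediate
26 | (3aR,7S,7aS)-1-hydroxy-7-isopropylhexahydro-2-benzofuran-4(1H)-one (cis-fused; 1-epimers) | O=C1CC[C@@H](C(C)C)[C@@H]2C(O)OC[C@@H]21 | intermediate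
27 | (3aR,7S,7aS)-7-isopropyl-1-(triethylsilyloxy)hexahydro-2-benzofuran-4(1H)-one (1-epimers) | O=C1CC[C@@H](C(C)C)[C@@H]2C(O[Si](CC)(CC)CC)OC[C@@H]21 | intermediate
28 | Barbier adduct: ester of acid 17 at the new CH2O group on C4 of 27 (tertiary C4-OH cis to the C3a–C3 bond; anomeric OSiEt3 kept) | CC(C)[C@H]1CCC(CO[Si](C(C)C)(C(C)C)C(C)C)=C[C@@H]1/C=C(\CO[Si](C(C)C)(C(C)C)C(C)C)C(=O)OC[C@@]1(O)CC[C@@H](C(C)C)[C@@H]2C(O[Si](CC)(CC)CC)OC[C@@H]21 | intermediate
29 | coupled lactol: 28 with the anomeric silyl group removed | CC(C)[C@H]1CCC(CO[Si](C(C)C)(C(C)C)C(C)C)=C[C@@H]1/C=C(\CO[Si](C(C)C)(C(C)C)C(C)C)C(=O)OC[C@@]1(O)CC[C@@H](C(C)C)[C@@H]2C(O)OC[C@@H]21 | intermediate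
30 | ring-opened hydroxymethyl bis-acrylate: cyclohexane with tertiary OH and the acyloxymethyl group of acid 17 at C1, CH2OH at C2, (E)-CH=C(CH2OTIPS)CO2t-Bu at C3 (cis to the C2 arm), isopropyl at C4 (trans to the C3 arm) | CC(C)[C@H]1CCC(CO[Si](C(C)C)(C(C)C)C(C)C)=C[C@@H]1/C=C(\CO[Si](C(C)C)(C(C)C)C(C)C)C(=O)OC[C@@]1(O)CC[C@@H](C(C)C)[C@H](/C=C(\CO[Si](C(C)C)(C(C)C)C(C)C)C(=O)OC(C)(C)C)[C@@H]1CO | intermediate
31 | aldehyde: 30 with the C2 CH2OH oxidised to CHO | CC(C)[C@H]1CCC(CO[Si](C(C)C)(C(C)C)C(C)C)=C[C@@H]1/C=C(\CO[Si](C(C)C)(C(C)C)C(C)C)C(=O)OC[C@@]1(O)CC[C@@H](C(C)C)[C@H](/C=C(\CO[Si](C(C)C)(C(C)C)C(C)C)C(=O)OC(C)(C)C)[C@@H]1C=O | intermediate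
32 | carboxylic acid: 30 with the C2 CH2OH oxidised to CO2H | CC(C)[C@H]1CCC(CO[Si](C(C)C)(C(C)C)C(C)C)=C[C@@H]1/C=C(\CO[Si](C(C)C)(C(C)C)C(C)C)C(=O)OC[C@@]1(O)CC[C@@H](C(C)C)[C@H](/C=C(\CO[Si](C(C)C)(C(C)C)C(C)C)C(=O)OC(C)(C)C)[C@@H]1C(=O)O | intermediate
33 | seco acid triol: 32 without the three silyl groups | CC(C)[C@H]1CCC(CO)=C[C@@H]1/C=C(\CO)C(=O)OC[C@@]1(O)CC[C@@H](C(C)C)[C@H](/C=C(\CO)C(=O)OC(C)(C)C)[C@@H]1C(=O)O | intermediate
34 | mixed 2,4,6-trichlorobenzoic anhydride of 33 | CC(C)[C@H]1CCC(CO)=C[C@@H]1/C=C(\CO)C(=O)OC[C@@]1(O)CC[C@@H](C(C)C)[C@H](/C=C(\CO)C(=O)OC(C)(C)C)[C@@H]1C(=O)OC(=O)c1c(Cl)cc(Cl)cc1Cl | intermediate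
35 | tert-butyl ester of the target (cis-fused seven-membered lactone closed) | CC(C)[C@H]1CCC(CO)=C[C@@H]1/C=C(\CO)C(=O)OC[C@@]1(O)CC[C@@H](C(C)C)[C@@H]2C=C(C(=O)OC(C)(C)C)COC(=O)[C@@H]21 | intermediate
36 | trimethylsilyl ester of the target with its three hydroxyls as trimethylsilyl ethers | CC(C)[C@H]1CCC(CO[Si](C)(C)C)=C[C@@H]1/C=C(\CO[Si](C)(C)C)C(=O)OC[C@@]1(O[Si](C)(C)C)CC[C@@H](C(C)C)[C@@H]2C=C(C(=O)O[Si](C)(C)C)COC(=O)[C@@H]21 | intermediate
37 | CNP0361406.3 | CC(C)[C@H]1CCC(CO)=C[C@@H]1/C=C(\CO)C(=O)OC[C@@]1(O)CC[C@@H](C(C)C)[C@@H]2C=C(C(=O)O)COC(=O)[C@@H]21 | target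

Step count and risks

Total step count: 19 (step 1 for the ylide, steps 2 to 9 for the left-hand fragment, steps 10 to 13 for the ketone, steps 14 to 19 for coupling and endgame).
Longest linear sequence: 14 steps (steps 2 to 9, then 14 to 19).

The three steps most likely to fail:

Risk 1, step 14 (the step that goes beyond known chemistry). The acyloxymethylsamarium species may transfer its own acyl group to the metallated carbon before it meets the ketone, or electron transfer may go to the ketone first, so that the fragments do not join. The fallback for step 14 uses known chemistry, sets out from 27 and comes back to the route at 28. Corey–Chaykovsky methylene transfer (Me3SI, n-BuLi, THF, −10 °C) should deliver CH2 from the convex face of 27 and give the spiro-epoxide F1. Acid 17 with Cs2CO3 in DMF at 70 °C should then open F1 at its CH2 terminus through the carboxylate and give 28; the citric acid work-up of step 14 converts 28 into 29.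

Risk 2, step 12. Epimerisation at the ring-fusion carbon may stay incomplete, or the ring oxygen may be lost by β-elimination during equilibration, so that trans-fused material persists. The fallback for step 12 sets the centre kinetically, sets out from 21 and comes back to the route at 26. A Morita–Baylis–Hillman reaction with aqueous formaldehyde (imidazole, THF/H2O, rt) should give (S)-2-(hydroxymethyl)-4-isopropylcyclohex-2-en-1-one F2. Conjugate addition of excess CH2=CHMgBr with CuBr·SMe2 (THF, −78 °C), followed by protonation of the enolate at −78 °C with 2,6-di-tert-butylphenol anti to the pseudo-axial vinyl group, should give the 2,3-cis ketone (2R,3S,4S)-2-(hydroxymethyl)-4-isopropyl-3-vinylcyclohexan-1-one F3. Ozonolysis of F3 (O3, then PPh3) passes through the 2,3-cis epimers of 24 and 25 and closes directly to 26.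

Risk 3, step 18. One of the two remote primary hydroxyls may be acylated, or oligomers may form, in competition with seven-membered ring closure. The fallback for step 18 lets ring-chain tautomerism choose the hydroxyl, sets out from 30 and comes back to the route at 35. Oxidation with 1,1,1-triacetoxy-1,1-dihydro-1,2-benziodoxol-3(1H)-one (NaHCO3, CH2Cl2) is stopped at aldehyde 31, which is isolated in this variant. HF·pyridine then frees the three primary hydroxyls; only the one on the neighbouring acrylate arm can reach the aldehyde, which should give the seven-membered lactol F4. Ag2CO3 on Celite (benzene, 80 °C) should oxidise the lactol F4 in preference to the allylic alcohols and give 35.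

Further compounds
F1 | step 14 | spiro-epoxide of 27: oxirane spiro-fused at C4 of the bicycle with its CH2 on the convex face | C1O[C@@]12CC[C@@H](C(C)C)[C@@H]3C(O[Si](CC)(CC)CC)OC[C@@H]32
F2 | step 12 | (S)-2-(hydroxymethyl)-4-isopropylcyclohex-2-en-1-one | CC(C)[C@@H]1CCC(=O)C(CO)=C1
F3 | step 12 | (2R,3S,4S)-2-(hydroxymethyl)-4-isopropyl-3-vinylcyclohexan-1-one (2,3-cis; 3,4-trans) | O=C1CC[C@@H](C(C)C)[C@H](C=C)[C@@H]1CO
F4 | step 18 | seven-membered lactol corresponding to 35 (lactone C=O replaced by CH–OH; lactol epimers) | CC(C)[C@H]1CCC(CO)=C[C@@H]1/C=C(\CO)C(=O)OC[C@@]1(O)CC[C@@H](C(C)C)[C@@H]2C=C(C(=O)OC(C)(C)C)COC(O)[C@@H]21
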